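**Retrosynthetic overview**
1. Target 16 comes from tris-benzyl ether 15 by global hydrogenolysis; C2 of 15 is set last, by Krapcho dealkoxycarbonylation and thermodynamic epimerisation of gem-diester 13.
2. 13 is cut at C1–C1′ (pendant aryl) and at C2–C3: Rh/chiral-diene conjugate arylation of arylidene malonate 10 with boronic acid 11, after which the malonate anion displaces the C3 mesylate.
3. 10 comes from aldehyde 8 and dimethyl malonate (Knoevenagel); 8 comes from O-benzylisovanillin via bromo acetal 3, whose Grignard reagent opens (S)-benzyl glycidyl ether (source of C3).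
4. Enabling feature: C1 is a benzylic CH on ring A (at C8a) and β to the C2 ester carbonyl, so it can be the electrophilic end of a C1=C2 alkylidene malonate; the ortho carbon C4a carries C4–C3, so the C2 carbanion formed on arylation sits in 6-exo reach of a leaving group on C3.
5. Ring order: both benzene rings are bought; the only ring formed is the carbocycle C1–C2–C3–C4–C4a–C8a, in step 6.

Key step: step 6

Remark: the sense of induction of the chiral diene–Rh catalyst on this arylidene malonate must be assigned on the first run; the route is written with (R,R)-Ph-bod* as the working choice for the ligand enantiomer that gives (R)-C1 as drawn, the antipode being equally available.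

**Step 1**
Reactants: 1 3-(benzyloxy)-4-methoxybenzaldehyde
Product: 2 5-(benzyloxy)-2-bromo-4-methoxybenzaldehyde
Conditions: Br2 (1.1 equiv), NaOAc, AcOH, rt
Reagents that add atoms: bromine BrBr
Why: Electrophilic aromatic bromination should go to the free position para to the benzyloxy group and ortho to the formyl group (as in the bromination of veratraldehyde); NaOAc buffers the HBr and protects the benzyl ether.

**Step 2**
Reactants: 2 5-(benzyloxy)-2-bromo-4-methoxybenzaldehyde
Product: 3 2-[5-(benzyloxy)-2-bromo-4-methoxyphenyl]-1,3-dioxolane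
Conditions: ethylene glycol, p-TsOH (cat.), toluene, reflux, Dean–Stark
Reagents that add atoms: ethylene glycol OCCO
Why: Acid-catalysed acetalisation with azeotropic removal of water masks the aldehyde so that an aryl Grignard reagent can be made at the ortho position.

**Step 3**
Reactants: 3 2-[5-(benzyloxy)-2-bromo-4-methoxyphenyl]-1,3-dioxolane; 4 (S)-benzyl glycidyl ether
Product: 6 (2S)-1-(benzyloxy)-3-[4-(benzyloxy)-2-(1,3-dioxolan-2-yl)-5-methoxyphenyl]propan-2-ol, via arylmagnesium bromide 5 (not isolated)
Conditions: Mg, I2 (cat.), THF, 40 °C; then CuI (10 mol %), 4, −30 → 0 °C; aqueous work-up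
Reagents that add atoms: none
Why: Magnesium insertion gives the aryl Grignard reagent, which under copper(I) catalysis opens the terminal epoxide at its CH2 carbon (SN2), so the stereocentre of the glycidyl ether is carried over untouched as the (S)-carbinol.

**Step 4**
Reactants: 6 (2S)-1-(benzyloxy)-3-[4-(benzyloxy)-2-(1,3-dioxolan-2-yl)-5-methoxyphenyl]propan-2-ol
Product: 8 (2S)-1-(benzyloxy)-3-[4-(benzyloxy)-2-formyl-5-methoxyphenyl]propan-2-yl methanesulfonate, via acetal mesylate 7 (not isolated)
Conditions: MsCl, Et3N, CH2Cl2, 0 °C; then 1 M HCl, THF, rt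
Reagents that add atoms: methanesulfonyl chloride CS(=O)(=O)Cl; water O
Why: O-Sulfonylation proceeds with retention at carbon, and the electron-rich aryl dioxolane is then hydrolysed by dilute acid, to which the sulfonate ester and the benzyl ethers are stable; mesylation comes first because the free hydroxy aldehyde would close to a lactol.

**Step 5**
Reactants: 8 (2S)-1-(benzyloxy)-3-[4-(benzyloxy)-2-formyl-5-methoxyphenyl]propan-2-yl methanesulfonate; 9 dimethyl malonate
Product: 10 dimethyl 2-({5-(benzyloxy)-2-[(2S)-3-(benzyloxy)-2-(methanesulfonyloxy)propyl]-4-methoxyphenyl}methylidene)propanedioate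
Conditions: piperidine (0.2 equiv), AcOH (0.2 equiv), toluene, 4 Å MS, 90 °C
Reagents that add atoms: none
Why: Knoevenagel condensation via the iminium ion gives the doubly activated alkene; the symmetrical malonate avoids any alkene-geometry issue, and the mesylate has no competent nucleophile under these weakly basic conditions.

**Step 6**
Reactants: 10 dimethyl 2-({5-(benzyloxy)-2-[(2S)-3-(benzyloxy)-2-(methanesulfonyloxy)propyl]-4-methoxyphenyl}methylidene)propanedioate; 11 [4-(benzyloxy)-3-methoxyphenyl]boronic acid
Product: 13 dimethyl (1R,3S)-7-(benzyloxy)-1-[4-(benzyloxy)-3-methoxyphenyl]-3-[(benzyloxy)methyl]-6-methoxy-3,4-dihydronaphthalene-2,2(1H)-dicarboxylate, via acyclic malonate adduct 12 (not isolated)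
Conditions: [RhCl(C2H4)2]2 (2.5 mol %), (R,R)-Ph-bod* (5.5 mol %), KOH (0.2 equiv), dioxane/H2O 10:1, 40 °C; then Cs2CO3 (2 equiv), DMF, 60 °C, same flask
Reagents that add atoms: none
Why: Transmetalation of 11 to the chiral-diene Rh(I) hydroxide gives an aryl–Rh species that inserts the C1=C2 bond of 10 on the face selected by the C2-symmetric diene, and protonolysis releases malonate 12; after Cs2CO3 is added, the cesium enolate of 12 (C2) displaces the C3 mesylate. The closest known reaction types are the Hayashi–Miyaura asymmetric 1,4-addition of arylboronic acids to doubly activated arylmethylene acceptors and the Michael-initiated ring closure by intramolecular malonate alkylation. The one ring closed is the carbocycle C1–C2–C3–C4–C4a–C8a of the tetralin, by a 6-exo-tet SN2 displacement. C1 is set by catalyst-controlled enantioface selection (the symmetrical malonate leaves no E/Z ambiguity), C3 by stereospecific inversion of the (S)-mesylate taken from the chiral pool, and C2 is not yet stereogenic. The step needs aryl transfer to the alkene in the presence of the sulfonate, and C-alkylation in preference to elimination or O-alkylation; the first is secured by the double ester activation of C1=C2, the second by the soft stabilised carbanion, the six-membered exo geometry preorganised by the ortho-disubstituted ring A, and a chair-like transition state in which the C1 aryl and the C3 benzyloxymethyl groups are both pseudo-equatorial (the 1,3-cis relationship needed is the matched case).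

**Step 7**
Reactants: 13 dimethyl (1R,3S)-7-(benzyloxy)-1-[4-(benzyloxy)-3-methoxyphenyl]-3-[(benzyloxy)methyl]-6-methoxy-3,4-dihydronaphthalene-2,2(1H)-dicarboxylate
Product: 15 methyl (1R,2S,3S)-7-(benzyloxy)-1-[4-(benzyloxy)-3-methoxyphenyl]-3-[(benzyloxy)methyl]-6-methoxy-1,2,3,4-tetrahydronaphthalene-2-carboxylate, via C2-epimeric monoester 14 (not isolated)
Conditions: LiCl (3 equiv), H2O (2 equiv), DMSO, 150 °C; crude product then NaOMe (0.3 equiv), MeOH/THF, 60 °C
Reagents that add atoms: none
Why: Krapcho dealkoxycarbonylation (chloride SN2 at a methyl ester, loss of CO2, protonation) should give both C2 epimers, and reversible methoxide enolisation then funnels them to the all-equatorial 1,2-trans-2,3-trans ester (thermodynamic epimerisation); C2 is the only acidic stereocentre and the protected CH2OBn group cannot lactonise.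

**Step 8**
Reactants: 15 methyl (1R,2S,3S)-7-(benzyloxy)-1-[4-(benzyloxy)-3-methoxyphenyl]-3-[(benzyloxy)methyl]-6-methoxy-1,2,3,4-tetrahydronaphthalene-2-carboxylate
Product: 16 methyl (1R,2S,3S)-7-hydroxy-1-(4-hydroxy-3-methoxyphenyl)-3-(hydroxymethyl)-6-methoxy-1,2,3,4-tetrahydronaphthalene-2-carboxylate
Conditions: H2 (1 atm), Pd(OH)2/C, EtOAc/MeOH, rt
Reagents that add atoms: none
Why: Catalytic hydrogenolysis should cleave the two aryl benzyl ethers and the alkyl benzyl ether under neutral conditions that neither epimerise C2 nor drive lactonisation of the trans-disposed hydroxy ester; the diarylmethine C–C bonds are inert.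

**Compound list**
1 | 3-(benzyloxy)-4-methoxybenzaldehyde (O-benzylisovanillin) | COc1ccc(C=O)cc1OCc1ccccc1 | starting material
2 | 5-(benzyloxy)-2-bromo-4-methoxybenzaldehyde | COc1cc(Br)c(C=O)cc1OCc1ccccc1 | intermediate
3 | 2-[5-(benzyloxy)-2-bromo-4-methoxyphenyl]-1,3-dioxolane | COc1cc(Br)c(C2OCCO2)cc1OCc1ccccc1 | intermediate
4 | (S)-benzyl glycidyl ether, (2S)-2-[(benzyloxy)methyl]oxirane | C1[C@H](O1)COCc2ccccc2 | starting material
5 | [4-(benzyloxy)-2-(1,3-dioxolan-2-yl)-5-methoxyphenyl]magnesium bromide | COc1cc([Mg]Br)c(C2OCCO2)cc1OCc1ccccc1 | intermediate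
6 | (2S)-1-(benzyloxy)-3-[4-(benzyloxy)-2-(1,3-dioxolan-2-yl)-5-methoxyphenyl]propan-2-ol | COc1cc(C[C@H](O)COCc2ccccc2)c(C2OCCO2)cc1OCc1ccccc1 | intermediate
7 | (2S)-1-(benzyloxy)-3-[4-(benzyloxy)-2-(1,3-dioxolan-2-yl)-5-methoxyphenyl]propan-2-yl methanesulfonate | COc1cc(C[C@H](OS(C)(=O)=O)COCc2ccccc2)c(C2OCCO2)cc1OCc1ccccc1 | intermediate
8 | (2S)-1-(benzyloxy)-3-[4-(benzyloxy)-2-formyl-5-methoxyphenyl]propan-2-yl methanesulfonate | COc1cc(C[C@H](OS(C)(=O)=O)COCc2ccccc2)c(C=O)cc1OCc1ccccc1 | intermediate
9 | dimethyl malonate | COC(=O)CC(=O)OC | starting material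
10 | dimethyl 2-({5-(benzyloxy)-2-[(2S)-3-(benzyloxy)-2-(methanesulfonyloxy)propyl]-4-methoxyphenyl}methylidene)propanedioate | COC(=O)C(C(=O)OC)=Cc1cc(OCc2ccccc2)c(OC)cc1C[C@H](OS(C)(=O)=O)COCc1ccccc1 | intermediate
11 | [4-(benzyloxy)-3-methoxyphenyl]boronic acid | COc1cc(B(O)O)ccc1OCc1ccccc1 | starting material
12 | dimethyl 2-[(R)-[4-(benzyloxy)-3-methoxyphenyl]{5-(benzyloxy)-2-[(2S)-3-(benzyloxy)-2-(methanesulfonyloxy)propyl]-4-methoxyphenyl}methyl]propanedioate | COC(=O)C(C(=O)OC)[C@H](c1ccc(OCc2ccccc2)c(OC)c1)c1cc(OCc2ccccc2)c(OC)cc1C[C@H](OS(C)(=O)=O)COCc1ccccc1 | intermediate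
13 | dimethyl (1R,3S)-7-(benzyloxy)-1-[4-(benzyloxy)-3-methoxyphenyl]-3-[(benzyloxy)methyl]-6-methoxy-3,4-dihydronaphthalene-2,2(1H)-dicarboxylate (aryl and CH2OBn cis) | COC(=O)C1(C(=O)OC)[C@@H](COCc3ccccc3)Cc2cc(OC)c(OCc3ccccc3)cc2[C@H]1c1ccc(OCc2ccccc2)c(OC)c1 | intermediate
14 | methyl (1R,2R,3S)-7-(benzyloxy)-1-[4-(benzyloxy)-3-methoxyphenyl]-3-[(benzyloxy)methyl]-6-methoxy-1,2,3,4-tetrahydronaphthalene-2-carboxylate (C2 epimer, ester cis to both neighbours) | COC(=O)[C@H]1[C@@H](COCc3ccccc3)Cc2cc(OC)c(OCc3ccccc3)cc2[C@H]1c1ccc(OCc2ccccc2)c(OC)c1 | intermediate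
15 | methyl (1R,2S,3S)-7-(benzyloxy)-1-[4-(benzyloxy)-3-methoxyphenyl]-3-[(benzyloxy)methyl]-6-methoxy-1,2,3,4-tetrahydronaphthalene-2-carboxylate (1,2-trans, 2,3-trans) | COC(=O)[C@@H]1[C@@H](COCc3ccccc3)Cc2cc(OC)c(OCc3ccccc3)cc2[C@H]1c1ccc(OCc2ccccc2)c(OC)c1 | intermediate
16 | methyl (1R,2S,3S)-7-hydroxy-1-(4-hydroxy-3-methoxyphenyl)-3-(hydroxymethyl)-6-methoxy-1,2,3,4-tetrahydronaphthalene-2-carboxylate (1,2-trans, 2,3-trans) | COC(=O)[C@@H]1[C@@H](CO)Cc2cc(OC)c(O)cc2[C@H]1c1ccc(O)c(OC)c1 | target

Total step count: 8. Longest linear sequence: 8 steps (1 → 16).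

**Steps most likely to fail**

Step 6. Aryl–Rh insertion into the hindered, electron-rich, ortho-disubstituted arylidene malonate may be slow, so that protodeboronation or hydrolytic retro-Knoevenagel cleavage competes, and face discrimination may be insufficient. In the second stage the congested malonate anion may close slowly on the secondary mesylate, so that β-elimination towards the styrene or ester hydrolysis takes over. Fallback, setting out from 8: Horner–Wadsworth–Emmons olefination with trimethyl phosphonoacetate (LiCl, DBU, MeCN, rt) should give methyl (E)-cinnamate F1. Rh/chiral-diene asymmetric 1,4-addition of 11 to this cinnamate (the best-precedented substrate class for 3,3-diarylpropanoates) should give methyl 3,3-diarylpropanoate F2. KHMDS (THF, −78 → 0 °C) should then close the ring by 6-exo-tet alkylation of the less hindered, more reactive ester enolate with inversion at C3. Allylic 1,3-strain keeps C1–H in the enolate plane, so the 1,2-trans ester is expected kinetically. This comes back to the route at 15 and bypasses 10, 13 and the decarboxylation.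

Step 5. Condensation of the electron-rich, ortho-substituted aldehyde may be sluggish, and prolonged heating with amine may erode the secondary mesylate by substitution or elimination. Fallback, setting out from 8: condensation with aniline (MgSO4, CH2Cl2, rt) should give N-phenyl imine F3. Its reaction with dimethyl malonate 9 (AcOH cat., toluene, 50 °C) proceeds by Mannich-type addition and loss of aniline, so the C–C bond forms on a preformed C=N electrophile at lower temperature. This comes back to the route at 10.

Step 7. Chloride-induced demethylation at the doubly flanked gem-diester may be slow at 150 °C and cost material (benzyl ether cleavage, ester hydrolysis), and the C2 equilibrium may stop short of completion. Fallback, setting out from 13: mono-saponification of the less hindered ester (KOH 1.1 equiv, MeOH/THF/H2O, 40 °C, then acidification) should give malonic half-acid F4. Thermal decarboxylation (toluene, Et3N cat., 110 °C) and the same methoxide equilibration come back to the route at 15. If the equilibrium itself is unfavourable, 14 is separated and resubmitted, or C2 is set kinetically by the enolate cyclisation described for step 6.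

**Further compounds**
F1 | step 6 | methyl (2E)-3-{5-(benzyloxy)-2-[(2S)-3-(benzyloxy)-2-(methanesulfonyloxy)propyl]-4-methoxyphenyl}prop-2-enoate | COC(=O)/C=C/c1cc(OCc2ccccc2)c(OC)cc1C[C@H](OS(C)(=O)=O)COCc1ccccc1
F2 | step 6 | methyl (3R)-3-[4-(benzyloxy)-3-methoxyphenyl]-3-{5-(benzyloxy)-2-[(2S)-3-(benzyloxy)-2-(methanesulfonyloxy)propyl]-4-methoxyphenyl}propanoate | COC(=O)C[C@H](c1ccc(OCc2ccccc2)c(OC)c1)c1cc(OCc2ccccc2)c(OC)cc1C[C@H](OS(C)(=O)=O)COCc1ccccc1
F3 | step 5 | (2S)-1-(benzyloxy)-3-{4-(benzyloxy)-5-methoxy-2-[(E)-(phenylimino)methyl]phenyl}propan-2-yl methanesulfonate | COc1cc(C[C@H](OS(C)(=O)=O)COCc2ccccc2)c(/C=N/c2ccccc2)cc1OCc1ccccc1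
F4 | step 7 | (1R,2R,3S)-7-(benzyloxy)-1-[4-(benzyloxy)-3-methoxyphenyl]-3-[(benzyloxy)methyl]-6-methoxy-2-(methoxycarbonyl)-1,2,3,4-tetrahydronaphthalene-2-carboxylic acid (carboxyl trans to the C1 aryl and C3 CH2OBn groups) | OC(=O)[C@]1(C(=O)OC)[C@@H](COCc3ccccc3)Cc2cc(OC)c(OCc3ccccc3)cc2[C@H]1c1ccc(OCc2ccccc2)c(OC)c1
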